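Locants used throughout (own skeleton numbering): C1–C5 = hydroxypentyl chain (C3 = carbinol); C6 = quaternary carbon bearing C7H2OH; C8 = ring D CH; C9, C10 = ring C CH2; C11=C12 = alkene; C13 = ring-fusion CH; C14, C15 = ring A CH2; C16 = CH–CO2Me; C17 = ring B CH2; C18 = quaternary ring-fusion carbon; C19, C21 = the two NCH2. Ring A = cyclopentene, ring B = ester-bearing cyclopentane, ring C = seven-membered carbocycle, ring D = N-methylpiperidine.
Retrosynthetic cuts, in order: the two silyl ethers; C18–C19 (ring D, iminium–alkene cyclisation that also moves the alkene from C12=C18 to C11=C12); C6–C8 and C10–C11 together (ring C, alkenyl-carbene (4+3)); C12–C18 and C6–C7 together (ring B, carbopalladation/Stille); C16–C17 (lactone alkylation); C17–C18 and C4–C5 (acetylide and epoxide chemistry).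
Enabling feature: C11, C12, C18 and C6 are a contiguous four-carbon edge of ring C shared with rings A and B. With the CH2N arm (C19) taken off C18, that edge is an s-cis-locked semicyclic diene C11=C12–C18=C6 (ring A double bond plus an exocyclic alkylidene on ring B), the 4π partner for the three-carbon alkenyl carbene C10–C9–C8.
Forward ring order: ring A (purchased bicyclic lactone), then ring B, then ring C (key step), then ring D.
Stereochemistry: C13 from the enantiopure lactone; C16 by exo alkylation of its enolate; C3 from (S)-1,2-epoxybutane; C6 and C8 from the Z diene geometry (syn carbopalladation), carbene attack on the convex face and the boat Cope transition state; C18 by tether-directed C–C bond formation.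
Helpers and their removal: N-nosylhydrazone (carbene source), transient cyclopropane (consumed in the key step), C9=C10 alkene (diimide, step 15), C12=C18 alkene (transposed in step 16), Boc and two TBDPS groups (steps 16 and 17).
Key step: step 14

Assumption: compounds 1, 2, 8, 9 and 12 and all reagents named are taken as catalogue chemicals; the route is a paper design and no step has been run.

Step 1
Reactants: 1 (S)-2-ethyloxirane; 2 trimethyl(prop-1-yn-1-yl)silane
Product: 4 (S)-hept-6-yn-3-ol, via silylated alkynol 3 (not isolated)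
Conditions: 2, n-BuLi, TMEDA, THF, −78 to 0 °C; then 1, −20 °C to rt; crude, K2CO3 (cat.), MeOH, rt
Reagents that add atoms: none
Why: Propargylic lithiation of 2 and SN2 opening of the epoxide at its CH2 carbon (epoxide alkylation) should leave the purchased stereocentre untouched as C3, and methanolysis then cleaves the alkynyl C–Si bond.

Step 2
Reactants: 4 (S)-hept-6-yn-3-ol
Product: 5 (S)-tert-butyl(hept-6-yn-3-yloxy)diphenylsilane
Conditions: TBDPSCl, imidazole, DMF, rt
Reagents that add atoms: tert-butylchlorodiphenylsilane, CC(C)(C)[Si](Cl)(c1ccccc1)c1ccccc1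
Why: Imidazole-promoted O-silylation installs a TBDPS ether chosen to survive the later base, palladium and acid steps.

Step 3
Reactants: 5 (S)-tert-butyl(hept-6-yn-3-yloxy)diphenylsilane
Product: 6 (S)-6-[(tert-butyldiphenylsilyl)oxy]oct-2-yn-1-ol
Conditions: n-BuLi, THF, −78 °C; (CH2O)n, −78 °C to rt
Reagents that add atoms: formaldehyde (as paraformaldehyde), C=O
Why: Deprotonation of the terminal alkyne and addition of the acetylide to formaldehyde (hydroxymethylation) adds C17.

Step 4
Reactants: 6 (S)-6-[(tert-butyldiphenylsilyl)oxy]oct-2-yn-1-ol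
Product: 7 (S)-[(8-bromooct-6-yn-3-yl)oxy](tert-butyl)diphenylsilane
Conditions: CBr4, PPh3, CH2Cl2, 0 °C
Reagents that add atoms: tetrabromomethane, BrC(Br)(Br)Br
Why: Appel bromination converts the primary propargylic alcohol into an SN2-reactive bromide without touching the silyl ether.

Step 5
Reactants: 8 tert-butyl methyl(2-oxoethyl)carbamate; 9 (triphenylphosphoranylidene)acetaldehyde
Product: 10 tert-butyl methyl[(E)-4-oxobut-2-en-1-yl]carbamate
Conditions: PhMe, 60 °C
Reagents that add atoms: none
Why: Wittig olefination with the stabilised formyl ylide should give the E enal that carries C8, C9, C10 and C21.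

Step 6
Reactants: 10 tert-butyl methyl[(E)-4-oxobut-2-en-1-yl]carbamate
Product: 11 N-nosylhydrazone of 10 (tert-butyl methyl[(2E)-4-{2-[(2-nitrophenyl)sulfonyl]hydrazinylidene}but-2-en-1-yl]carbamate)
Conditions: 2-nitrobenzenesulfonohydrazide, THF/MeOH, 0 °C
Reagents that add atoms: 2-nitrobenzenesulfonohydrazide, NNS(=O)(=O)c1ccccc1[N+](=O)[O-]
Why: Condensation with the sulfonyl hydrazide gives an N-nosylhydrazone, a storable diazo surrogate that fragments under base near room temperature (Bamford–Stevens type).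

Step 7
Reactants: 12 (3aR,6aS)-3,3a,6,6a-tetrahydro-2H-cyclopenta[b]furan-2-one
Product: 13 (3aS,6aS)-hexahydro-2H-cyclopenta[b]furan-2-one
Conditions: H2 (1 atm), Pd/C, EtOAc, rt
Reagents that add atoms: none
Why: Catalytic hydrogenation removes the ring alkene, which would otherwise compete for the carbene in step 14, and leaves both stereocentres untouched.

Step 8
Reactants: 13 (3aS,6aS)-hexahydro-2H-cyclopenta[b]furan-2-one; 7 (S)-[(8-bromooct-6-yn-3-yl)oxy](tert-butyl)diphenylsilane
Product: 14 (3S,3aS,6aS)-3-{(6S)-6-[(tert-butyldiphenylsilyl)oxy]oct-2-yn-1-yl}hexahydro-2H-cyclopenta[b]furan-2-one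
Conditions: LiN(i-Pr)2, THF, −78 °C; then 7, DMPU, −78 to −30 °C
Reagents that add atoms: none
Why: Lactone enolate alkylation (SN2) should occur on the convex face of the cis-fused bicycle, cis to the ring-fusion hydrogens, which sets C16 relative to C13.

Step 9
Reactants: 14 alkylated lactone
Product: 16 methyl (2S,8S)-8-[(tert-butyldiphenylsilyl)oxy]-2-[(1S,2S)-2-hydroxycyclopentyl]dec-4-ynoate, via potassium hydroxy carboxylate 15 (not isolated)
Conditions: KOH, MeOH/H2O, rt; evaporate; MeI, DMF, 0 °C to rt
Reagents that add atoms: potassium hydroxide, [K+].[OH-]; iodomethane, CI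
Why: Saponification followed by SN2 O-methylation of the carboxylate under non-acidic conditions opens the lactone without giving the hydroxy acid a chance to relactonise.

Step 10
Reactants: 16 hydroxy ester
Product: 17 methyl (2S,8S)-8-[(tert-butyldiphenylsilyl)oxy]-2-[(1S)-2-oxocyclopentyl]dec-4-ynoate
Conditions: Dess–Martin periodinane, NaHCO3, CH2Cl2, 0 °C
Reagents that add atoms: none
Why: Dess–Martin oxidation under buffered conditions should give the cyclopentanone without epimerising the adjacent C13 and C16 centres.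

Step 11
Reactants: 17 keto ester
Product: 18 methyl (2S,8S)-8-[(tert-butyldiphenylsilyl)oxy]-2-[(1S)-2-{[(trifluoromethyl)sulfonyl]oxy}cyclopent-2-en-1-yl]dec-4-ynoate
Conditions: KN(SiMe3)2, THF, −78 °C; PhNTf2, −78 to 0 °C
Reagents that add atoms: N-phenylbis(trifluoromethanesulfonimide), O=S(=O)(N(c1ccccc1)S(=O)(=O)C(F)(F)F)C(F)(F)F
Why: Kinetic deprotonation at the unhindered C11 methylene and O-sulfonylation of the enolate (enol triflate formation) fix the C11=C12 position and leave C13 untouched.

Step 12
Reactants: 18 enol triflate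
Product: 19 methyl (1S,3Z,6aS)-3-{(5S)-5-[(tert-butyldiphenylsilyl)oxy]-1-hydroxyheptan-2-ylidene}-1,2,3,5,6,6a-hexahydropentalene-1-carboxylate
Conditions: Pd(PPh3)4 (5 mol %), Bu3SnCH2OH, LiCl, 1,4-dioxane, 90 °C
Reagents that add atoms: (tributylstannyl)methanol, CCCC[Sn](CCCC)(CCCC)CO
Why: Oxidative addition of zerovalent palladium, 5-exo-dig syn carbopalladation of the alkyne (closing ring B) and Stille coupling of the alkenylpalladium intermediate with the hydroxymethylstannane (cyclisation–anion capture) should give the s-cis diene with CH2OH cis to C12, because carbon and palladium add to the same side of the alkyne.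

Step 13
Reactants: 19 dienyl alcohol
Product: 20 methyl (1S,3Z,6aS)-3-{(5S)-1,5-bis[(tert-butyldiphenylsilyl)oxy]heptan-2-ylidene}-1,2,3,5,6,6a-hexahydropentalene-1-carboxylate
Conditions: TBDPSCl, imidazole, DMAP (cat.), CH2Cl2, rt
Reagents that add atoms: tert-butylchlorodiphenylsilane, CC(C)(C)[Si](Cl)(c1ccccc1)c1ccccc1
Why: O-Silylation masks the allylic alcohol against O–H insertion in step 14 and against cation capture in step 16.

Step 14
Reactants: 20 bis-silyl diene; 11 N-nosylhydrazone
Product: 23 bis-silyl cyclohepta-1,4-diene cycloadduct (rings A/B/C; C9=C10 and C12=C18 alkenes; CH2N(Me)Boc on C8), via diazoalkene 21 (not isolated), via divinylcyclopropane 22 (not isolated)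
Conditions: 11, NaH, THF, −20 °C (sodium salt); added over 4 h to 20, Rh2(O2CCF3)4 (2 mol %), PhCF3, 35 °C; then 80 °C
Reagents that add atoms: none
Why: Base turns hydrazone 11 into diazoalkene 21, Rh2(O2CCF3)4 converts it into an electrophilic divalent-rhodium alkenyl carbene that cyclopropanates the C11=C12 bond of diene 20, and the resulting divinylcyclopropane 22 undergoes a Cope (3,3-sigmatropic) rearrangement, so that C10–C11 (kept from the cyclopropanation) and C6–C8 (made in the sigmatropic shift) arise in one operation while the temporary C10–C12 bond is broken. The closest known reaction type is the tandem cyclopropanation/divinylcyclopropane–Cope rearrangement, a formal (4+3) cycloaddition of metal alkenyl carbenes, non-acceptor ones included, with 1,3-dienes. Ring C is closed by a (2+1) cycloaddition followed by 3,3-sigmatropic ring expansion of the cis-divinylcyclopropane through a boat transition state; the cyclopropane is the only other ring formed and it is consumed. C6 is controlled by the Z geometry of the C18=C6 bond together with the face of attack, C8 by the E alkene of the carbene and the boat geometry, which places CH2N cis to the C5 chain, and the transient C11 centre by the same facial choice. The step needs site selectivity for the trisubstituted C11=C12 bond over the tetrasubstituted C18=C6 bond, which the steric difference secures, and facial selectivity, which the convex face bearing H13 and lying opposite the C16 ester secures. A trans-divinylcyclopropane, if formed, should equilibrate on heating by reversible homolysis of the doubly allylic C10–C12 bond and drain through the same Cope channel.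

Step 15
Reactants: 23 cycloadduct
Product: 24 bis-silyl cycloheptene (C9–C10 saturated, C12=C18 retained)
Conditions: 2-nitrobenzenesulfonohydrazide, Et3N, CH2Cl2, rt
Reagents that add atoms: none
Why: Diimide transfer hydrogenation should reduce the cis-disubstituted C9=C10 bond and leave the tetrasubstituted C12=C18 bond untouched, which removes the alkene that would open an aza-Cope channel in step 16.

Step 16
Reactants: 24 bis-silyl cycloheptene
Product: 26 bis-TBDPS ether of the target, via ammonium trifluoroacetate 25 (not isolated)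
Conditions: TFA, CH2Cl2, 0 °C; evaporate; (CH2O)n, MeCN, 70 °C; aq. NaHCO3
Reagents that add atoms: formaldehyde (as paraformaldehyde), C=O
Why: Acidolysis of the carbamate and condensation with formaldehyde give an N-methyl-N-methyleneiminium ion whose carbon (C19) attacks C18 of the tetrasubstituted alkene in a six-membered aza-Prins (iminium–alkene) cyclisation from the face on which the tether lies, which sets the C18 quaternary centre, and loss of the C11 proton from the tertiary C12 cation should place the double bond at C11=C12.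

Step 17
Reactants: 26 bis-TBDPS ether of the target
Product: 27 target CNP0291564.1
Conditions: Bu4NF, AcOH, THF, rt to 45 °C
Reagents that add atoms: none
Why: Buffered fluoride desilylation should cleave both silyl ethers without epimerising C16 or touching the methyl ester.

Compound list
1 | (S)-2-ethyloxirane | CC[C@H]1CO1 | starting material
2 | trimethyl(prop-1-yn-1-yl)silane | CC#C[Si](C)(C)C | starting material
3 | (S)-7-(trimethylsilyl)hept-6-yn-3-ol | CC[C@H](O)CCC#C[Si](C)(C)C | intermediate
4 | (S)-hept-6-yn-3-ol | CC[C@H](O)CCC#C | intermediate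
5 | (S)-tert-butyl(hept-6-yn-3-yloxy)diphenylsilane | CC[C@H](O[Si](c1ccccc1)(c1ccccc1)C(C)(C)C)CCC#C | intermediate
6 | (S)-6-[(tert-butyldiphenylsilyl)oxy]oct-2-yn-1-ol | CC[C@H](O[Si](c1ccccc1)(c1ccccc1)C(C)(C)C)CCC#CCO | intermediate
7 | (S)-[(8-bromooct-6-yn-3-yl)oxy](tert-butyl)diphenylsilane | CC[C@H](O[Si](c1ccccc1)(c1ccccc1)C(C)(C)C)CCC#CCBr | intermediate
8 | tert-butyl methyl(2-oxoethyl)carbamate | CN(CC=O)C(=O)OC(C)(C)C | starting material
9 | (triphenylphosphoranylidene)acetaldehyde | O=CC=P(c1ccccc1)(c1ccccc1)c1ccccc1 | starting material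
10 | tert-butyl methyl[(E)-4-oxobut-2-en-1-yl]carbamate | CN(C/C=C/C=O)C(=O)OC(C)(C)C | intermediate
11 | N-nosylhydrazone of 10 | CN(C/C=C/C=N/NS(=O)(=O)c1ccccc1[N+](=O)[O-])C(=O)OC(C)(C)C | intermediate
12 | (3aR,6aS)-3,3a,6,6a-tetrahydro-2H-cyclopenta[b]furan-2-one, i.e. (1S,5R)-2-oxabicyclo[3.3.0]oct-6-en-3-one | C1[C@H]2[C@@H](C=C1)CC(=O)O2 | starting material
13 | (3aS,6aS)-hexahydro-2H-cyclopenta[b]furan-2-one | C1[C@H]2[C@@H](CC1)CC(=O)O2 | intermediate
14 | (3S,3aS,6aS)-3-{(6S)-6-[(tert-butyldiphenylsilyl)oxy]oct-2-yn-1-yl}hexahydro-2H-cyclopenta[b]furan-2-one | C1[C@H]2[C@@H](CC1)[C@@H](C(=O)O2)CC#CCC[C@@H](O[Si](c1ccccc1)(c1ccccc1)C(C)(C)C)CC | intermediate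
15 | potassium (2S,8S)-8-[(tert-butyldiphenylsilyl)oxy]-2-[(1S,2S)-2-hydroxycyclopentyl]dec-4-ynoate | C1[C@H](O)[C@@H](CC1)[C@@H](C(=O)[O-])CC#CCC[C@@H](O[Si](c1ccccc1)(c1ccccc1)C(C)(C)C)CC.[K+] | intermediate
16 | methyl (2S,8S)-8-[(tert-butyldiphenylsilyl)oxy]-2-[(1S,2S)-2-hydroxycyclopentyl]dec-4-ynoate | C1[C@H](O)[C@@H](CC1)[C@@H](C(=O)OC)CC#CCC[C@@H](O[Si](c1ccccc1)(c1ccccc1)C(C)(C)C)CC | intermediate
17 | methyl (2S,8S)-8-[(tert-butyldiphenylsilyl)oxy]-2-[(1S)-2-oxocyclopentyl]dec-4-ynoate | C1C(=O)[C@@H](CC1)[C@@H](C(=O)OC)CC#CCC[C@@H](O[Si](c1ccccc1)(c1ccccc1)C(C)(C)C)CC | intermediate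
18 | methyl (2S,8S)-8-[(tert-butyldiphenylsilyl)oxy]-2-[(1S)-2-{[(trifluoromethyl)sulfonyl]oxy}cyclopent-2-en-1-yl]dec-4-ynoate | C1=C(OS(=O)(=O)C(F)(F)F)[C@@H](CC1)[C@@H](C(=O)OC)CC#CCC[C@@H](O[Si](c1ccccc1)(c1ccccc1)C(C)(C)C)CC | intermediate
19 | methyl (1S,3Z,6aS)-3-{(5S)-5-[(tert-butyldiphenylsilyl)oxy]-1-hydroxyheptan-2-ylidene}-1,2,3,5,6,6a-hexahydropentalene-1-carboxylate (rings A and B; CH2OH cis to C12) | C1=C2[C@@H](CC1)[C@@H](C(=O)OC)C/C2=C(/CO)\CC[C@@H](O[Si](c1ccccc1)(c1ccccc1)C(C)(C)C)CC | intermediate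
20 | methyl (1S,3Z,6aS)-3-{(5S)-1,5-bis[(tert-butyldiphenylsilyl)oxy]heptan-2-ylidene}-1,2,3,5,6,6a-hexahydropentalene-1-carboxylate | C1=C2[C@@H](CC1)[C@@H](C(=O)OC)C/C2=C(/CO[Si](c1ccccc1)(c1ccccc1)C(C)(C)C)\CC[C@@H](O[Si](c1ccccc1)(c1ccccc1)C(C)(C)C)CC | intermediate
21 | tert-butyl [(E)-4-diazobut-2-en-1-yl](methyl)carbamate | CN(C/C=C/C=[N+]=[N-])C(=O)OC(C)(C)C | intermediate
22 | cis-divinylcyclopropane: cyclopropane C10–C11–C12 on the H13 face of 20, C10 bearing the (E)-CH=CH–CH2N(Me)Boc group cis to C18 | CC[C@H](O[Si](c5ccccc5)(c5ccccc5)C(C)(C)C)CC/C(CO[Si](c5ccccc5)(c5ccccc5)C(C)(C)C)=C1\C[C@H](C(=O)OC)[C@@H]2CC[C@H]3[C@H](/C=C/CN(C)C(=O)OC(C)(C)C)[C@@]123 | intermediate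
23 | (4+3) cycloadduct: rings A, B and C with C9=C10 and C12=C18 double bonds, C6 bearing CH2OTBDPS and the silyloxypentyl chain, C8 bearing CH2N(Me)Boc | CC[C@H](O[Si](c5ccccc5)(c5ccccc5)C(C)(C)C)CC[C@]1(CO[Si](c5ccccc5)(c5ccccc5)C(C)(C)C)[C@H](CN(C)C(=O)OC(C)(C)C)C=C[C@H]3C=4[C@@H](CC3)[C@@H](C(=O)OC)CC=41 | intermediate
24 | 9,10-dihydro derivative of 23 (only the C12=C18 alkene left) | CC[C@H](O[Si](c5ccccc5)(c5ccccc5)C(C)(C)C)CC[C@]1(CO[Si](c5ccccc5)(c5ccccc5)C(C)(C)C)[C@H](CN(C)C(=O)OC(C)(C)C)CC[C@H]3C=4[C@@H](CC3)[C@@H](C(=O)OC)CC=41 | intermediate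
25 | N-methylammonium trifluoroacetate from Boc cleavage of 24 | CC[C@H](O[Si](c5ccccc5)(c5ccccc5)C(C)(C)C)CC[C@]1(CO[Si](c5ccccc5)(c5ccccc5)C(C)(C)C)[C@H](CNC)CC[C@H]3C=4[C@@H](CC3)[C@@H](C(=O)OC)CC=41.OC(=O)C(F)(F)F | intermediate
26 | bis-TBDPS ether of the target (rings A–D complete, C11=C12 alkene) | CC[C@H](O[Si](c5ccccc5)(c5ccccc5)C(C)(C)C)CC[C@]1(CO[Si](c5ccccc5)(c5ccccc5)C(C)(C)C)[C@H]2CCC3=C4[C@@H](CC3)[C@@H](C(=O)OC)C[C@]41CN(C)C2 | intermediate
27 | target CNP0291564.1 | CC[C@H](O)CC[C@]1(CO)[C@H]2CCC3=C4[C@@H](CC3)[C@@H](C(=O)OC)C[C@]41CN(C)C2 | target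

Total steps: 17 (chain fragment 4, carbene fragment 2, core 11). Longest linear sequence: 14 steps (steps 1–4, then 8–17).

Steps most likely to fail

Step 14. The diazoalkene may close to a pyrazole or dimerise faster than the hindered trisubstituted alkene is cyclopropanated. The Z diene may undergo a 1,5-hydrogen shift on heating. A rearrangement through the open diradical instead of the boat transition state may erode the C8 configuration. Fallback (donor/acceptor carbene with a removable ester on the carbene carbon), setting out from 20 and coming back at 24: Wittig olefination of purchasable tert-butyl methyl(3-oxopropyl)carbamate with benzyl (triphenylphosphoranylidene)acetate should give benzyl (E)-5-[(tert-butoxycarbonyl)(methyl)amino]pent-2-enoate F1. Deconjugative diazo transfer (4-acetamidobenzenesulfonyl azide, DBU, MeCN) should give benzyl (E)-5-[(tert-butoxycarbonyl)(methyl)amino]-2-diazopent-3-enoate F2. Its Rh2(OAc)4-catalysed decomposition in the presence of 20 (tandem cyclopropanation/Cope rearrangement of an ester-stabilised alkenyl carbene) should give the C10 benzyl ester cycloadduct F3. H2 over Pd/C should saturate the C9=C10 enoate and cleave the benzyl ester to the C10 carboxylic acid F4. Coupling with N-hydroxypyridine-2-thione (DCC) should give the thiohydroxamate ester F5, and Barton decarboxylation (t-BuSH, visible light) should then return 24.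

Step 16. The C12 cation may lose the C13 proton instead of the C11 proton, and acid may shift the tetrasubstituted alkene before the iminium ion closes. Fallback (hydrative cyclisation, then stereospecific elimination), setting out from 24 and coming back at 26: after the same Boc cleavage (via 25), aqueous formaldehyde in THF–water at 40 °C should let water capture the tertiary cation. This should give the tertiary C12 alcohol F6, with hydroxyl cis to H13, the only face that keeps rings A and B cis-fused. POCl3 in pyridine (anti-periplanar E2) can then remove only H11, which is trans to the hydroxyl whereas H13 is cis, and should give 26.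

Step 12. The alkenyl triflate may undergo direct Stille coupling before carbopalladation. Slow transmetalation at the congested alkenylpalladium intermediate may allow E/Z isomerisation or protodepalladation. Fallback (boron capture and one-carbon homologation), setting out from 18 and coming back at 19: PdCl2(dppf), B2pin2 and KOAc in dioxane at 80 °C (5-exo-dig carbopalladation followed by Miyaura borylation) should give the dienylboronate F7. BrCH2Cl with n-BuLi in THF at −78 °C (Matteson homologation) should give the allylic boronate F8. NaBO3 in THF–water should oxidise it to 19 with the double-bond position and geometry retained.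

Further compounds
F1 | step 14 | benzyl (E)-5-[(tert-butoxycarbonyl)(methyl)amino]pent-2-enoate | CN(CC/C=C/C(=O)OCc1ccccc1)C(=O)OC(C)(C)C
F2 | step 14 | benzyl (E)-5-[(tert-butoxycarbonyl)(methyl)amino]-2-diazopent-3-enoate | CN(C/C=C/C(=[N+]=[N-])C(=O)OCc1ccccc1)C(=O)OC(C)(C)C
F3 | step 14 | analogue of 23 carrying CO2Bn on C10 | CC[C@H](O[Si](c5ccccc5)(c5ccccc5)C(C)(C)C)CC[C@]1(CO[Si](c5ccccc5)(c5ccccc5)C(C)(C)C)[C@H](CN(C)C(=O)OC(C)(C)C)C=C(C(=O)OCc5ccccc5)[C@H]3C=4[C@@H](CC3)[C@@H](C(=O)OC)CC=41
F4 | step 14 | analogue of 24 carrying CO2H on C10 (both C10 epimers) | CC[C@H](O[Si](c5ccccc5)(c5ccccc5)C(C)(C)C)CC[C@]1(CO[Si](c5ccccc5)(c5ccccc5)C(C)(C)C)[C@H](CN(C)C(=O)OC(C)(C)C)CC(C(=O)O)[C@H]3C=4[C@@H](CC3)[C@@H](C(=O)OC)CC=41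
F5 | step 14 | 2-thioxopyridin-1(2H)-yl ester of F4 | CC[C@H](O[Si](c5ccccc5)(c5ccccc5)C(C)(C)C)CC[C@]1(CO[Si](c5ccccc5)(c5ccccc5)C(C)(C)C)[C@H](CN(C)C(=O)OC(C)(C)C)CC(C(=O)ON6C=CC=CC6=S)[C@H]3C=4[C@@H](CC3)[C@@H](C(=O)OC)CC=41
F6 | step 16 | C12 tertiary alcohol with rings A–D closed (OH cis to H13, H11 trans to OH) | CC[C@H](O[Si](c5ccccc5)(c5ccccc5)C(C)(C)C)CC[C@]1(CO[Si](c5ccccc5)(c5ccccc5)C(C)(C)C)[C@H]2CC[C@H]3[C@@]4(O)[C@@H](CC3)[C@@H](C(=O)OC)C[C@]41CN(C)C2
F7 | step 12 | dienylboronate: analogue of 19 with Bpin on C6 in place of CH2OH | C1=C2[C@@H](CC1)[C@@H](C(=O)OC)C/C2=C(/B3OC(C)(C)C(C)(C)O3)\CC[C@@H](O[Si](c1ccccc1)(c1ccccc1)C(C)(C)C)CC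
F8 | step 12 | allylic boronate: analogue of 19 with CH2Bpin in place of CH2OH | C1=C2[C@@H](CC1)[C@@H](C(=O)OC)C/C2=C(/CB3OC(C)(C)C(C)(C)O3)\CC[C@@H](O[Si](c1ccccc1)(c1ccccc1)C(C)(C)C)CC
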